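The five-membered ring (C1–C5, daucane numbering) is cut at C1–C5. The resulting chain C6–C5–C4(OH)(iPr)–C3–C2–C1 is the opened six-membered ring of (S)-terpinen-4-ol, so the C4 carbinol is bought, not made. The key step exploits the 1,6-relation of C6 and C1 around C4. It is an amine-catalysed intramolecular aldol condensation of a silyl-protected keto aldehyde: C5, alpha to the C6 aldehyde, adds to the C1 ketone and water leaves. This re-closes the cleaved cyclohexene as a cyclopentenecarbaldehyde carrying C6 and the C8–C10 chain. C4 then relays every other centre: cuprate methylation sets C1, equilibration C5, chelated vinyl addition C6. Ring-closing metathesis forms the seven-membered ring.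

Key step: step 4

Atom numbers used below:
- C1 is the ring-fusion carbon bearing CH3.
- C2 and C3 are the CH2 groups of the five-membered ring.
- C4 is the carbinol carbon bearing isopropyl.
- C5 is the ring-fusion CH.
- C6 is the CH–O–anisoyl carbon.
- C7=C8(CH3) is the alkene.
- C9 and C10 are the CH2 groups of the seven-membered ring.

Assumption: (S)-terpinen-4-ol is bought in enantioenriched form. Its enantiomeric purity carries through the route because no bond at C4 is broken.

Step 1
Reactants: 1 (S)-terpinen-4-ol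
Product: 2 (S)-terpinen-4-yl tert-butyldimethylsilyl ether
Conditions: TBSOTf, 2,6-lutidine, CH2Cl2, 0 °C to rt
Reagents that add atoms: tert-butyldimethylsilyl triflate, CC(C)(C)[Si](C)(C)OS(=O)(=O)C(F)(F)F
Why: Silyl ether protection of the hindered tertiary alcohol with the reactive silyl triflate touches no stereocentre, and the ether later prevents hemiketal formation, retro-aldol cleavage and loss of the C4 oxygen.

Step 2
Reactants: 2 (S)-terpinen-4-yl tert-butyldimethylsilyl ether
Product: 4 (5S)-5-(tert-butyldimethylsilyloxy)-5-(2,2-dimethoxyethyl)-6-methylheptan-2-one, via methoxy hydroperoxide aldehyde 3 (not isolated)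
Conditions: O3, CH2Cl2/MeOH, −78 °C; TsOH·H2O (cat.), rt; NaHCO3, then Me2S, rt
Reagents that add atoms: ozone, [O-][O+]=O; methanol, CO
Why: Ozonolysis in methanol (Criegee mechanism) cleaves the only C=C with the more substituted end leaving as the carbonyl oxide that methanol traps, so only the free C6 aldehyde is acetalised before Me2S reduces the hydroperoxide to the methyl ketone, and C4 is untouched.

Step 3
Reactants: 4 (5S)-5-(tert-butyldimethylsilyloxy)-5-(2,2-dimethoxyethyl)-6-methylheptan-2-one
Product: 5 (8S)-8-(tert-butyldimethylsilyloxy)-8-(2,2-dimethoxyethyl)-2,9-dimethyldec-1-en-5-one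
Conditions: LiN(iPr)2 (LDA), THF, −78 °C; CH2=C(CH3)CH2Br, DMPU, −78 to −30 °C
Reagents that add atoms: 3-bromo-2-methylprop-1-ene, C=C(C)CBr
Why: Kinetic enolate alkylation, in which LDA deprotonates the unhindered CH3 rather than C2 and the terminal enolate displaces the allylic bromide (SN2), turns the old ring methyl into C10 and adds C9, C8 and the C8 methyl without creating a stereocentre.

Step 4
Reactants: 5 (8S)-8-(tert-butyldimethylsilyloxy)-8-(2,2-dimethoxyethyl)-2,9-dimethyldec-1-en-5-one
Product: 7 (5R)-5-(tert-butyldimethylsilyloxy)-2-(3-methylbut-3-en-1-yl)-5-(propan-2-yl)cyclopent-1-ene-1-carbaldehyde, via keto aldehyde 6 (not isolated)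
Conditions: PPTS, acetone/H2O, 50 °C; solvent switch; Bn2NH·CF3CO2H (30 mol %), toluene, 60 °C
Reagents that add atoms: water, O
Why: After mild hydrolysis of the acetal, the secondary ammonium salt turns aldehyde 6 into an enamine whose only nucleophilic carbon is C5; this carbon adds to the C1 ketone and the new tertiary carbinol is lost as water through the iminium ion, giving the conjugated, tetrasubstituted C1=C5 enal. The closest known reaction type is the amine-catalysed intramolecular aldol condensation of 6-oxoalkanals to 2-alkylcyclopent-1-enecarbaldehydes. The five-membered ring closes in the 5-(enolexo)-exo-trig mode, favoured by the fully substituted C4 in the tether, while closure through C10 would need a seven-membered ring. No new stereocentre is formed, since C1 and C5 become sp2, and the C4 centre carries no hydrogen and keeps its C–O bond. The step needs the aldehyde as donor and the ketone as acceptor, not the reverse aldol of C2 onto C6, and amine catalysis secures this because only the aldehyde forms an enamine at a useful rate. It also needs loss of the C1 hydroxyl and not of the C4 oxygen, which the bulky silyl ether secures by being the poorer leaving group under weakly acidic conditions and by blocking retro-aldol cleavage of C4–C5.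

Step 5
Reactants: 7 (5R)-5-(tert-butyldimethylsilyloxy)-2-(3-methylbut-3-en-1-yl)-5-(propan-2-yl)cyclopent-1-ene-1-carbaldehyde
Product: 8 (5R)-5-hydroxy-2-(3-methylbut-3-en-1-yl)-5-(propan-2-yl)cyclopent-1-ene-1-carbaldehyde
Conditions: HF·pyridine, pyridine, THF, 0 °C to rt
Reagents that add atoms: none
Why: Fluoride-driven desilylation (Si–F bond formation) frees the tertiary allylic alcohol, which no longer sits beta to an enolisable carbon and is needed next as directing and chelating group.

Step 6
Reactants: 8 (5R)-5-hydroxy-2-(3-methylbut-3-en-1-yl)-5-(propan-2-yl)cyclopent-1-ene-1-carbaldehyde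
Product: 10 (1R,2R,5S)-2-hydroxy-5-methyl-5-(3-methylbut-3-en-1-yl)-2-(propan-2-yl)cyclopentane-1-carbaldehyde, via C5-epimeric aldehyde 9 (not isolated)
Conditions: Me2CuLi (from MeLi and CuI, 3 equiv), Et2O, −78 to −20 °C; aq NH4Cl; then DBU (cat.), CH2Cl2, rt
Reagents that add atoms: lithium dimethylcuprate, [Li+].C[Cu-]C
Why: In this conjugate addition of a Gilman cuprate the C4 alkoxide guides the reagent and the isopropyl group shields the opposite face, so CH3 should enter C1 cis to the C4 oxygen, and base equilibration of the kinetic protonation product 9 through its enol should place the C5 formyl group trans to isopropyl and to the C10 chain (thermodynamic control, helped by an O–H···O=C hydrogen bond).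

Step 7
Reactants: 10 (1R,2R,5S)-2-hydroxy-5-methyl-5-(3-methylbut-3-en-1-yl)-2-(propan-2-yl)cyclopentane-1-carbaldehyde
Product: 11 (1R,2S,3S)-2-[(1S)-1-hydroxyprop-2-en-1-yl]-3-methyl-3-(3-methylbut-3-en-1-yl)-1-(propan-2-yl)cyclopentan-1-ol
Conditions: CH2=CHMgBr (3 equiv), THF, −78 °C; aq NH4Cl
Reagents that add atoms: vinylmagnesium bromide, C=C[Mg]Br
Why: In this chelation-controlled Grignard addition the C4 magnesium alkoxide and the aldehyde oxygen form a six-membered chelate, and vinyl attacks the face turned away from the quaternary C1, which should give the (6S) carbinol.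

Step 8
Reactants: 11 (1R,2S,3S)-2-[(1S)-1-hydroxyprop-2-en-1-yl]-3-methyl-3-(3-methylbut-3-en-1-yl)-1-(propan-2-yl)cyclopentan-1-ol
Product: 12 (3R,3aS,4S,8aS)-6,8a-dimethyl-3-(propan-2-yl)-1,2,3,3a,4,7,8,8a-octahydroazulene-3,4-diol
Conditions: second-generation Grubbs catalyst RuCl2(=CHPh)(PCy3)(H2IMes) (5 mol %), CH2Cl2, 40 °C
Reagents that add atoms: none
Why: Ring-closing olefin metathesis of the vinyl carbinol with the 1,1-disubstituted alkene releases ethene and forms the trisubstituted C7=C8 bond of the seven-membered ring, the trans relation of C6 and C10 on the cyclopentane fixes the trans ring fusion, and no stereocentre changes.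

Step 9
Reactants: 12 (3R,3aS,4S,8aS)-6,8a-dimethyl-3-(propan-2-yl)-1,2,3,3a,4,7,8,8a-octahydroazulene-3,4-diol
Product: 13 (3R,3aS,4S,8aS)-3-hydroxy-6,8a-dimethyl-3-(propan-2-yl)-1,2,3,3a,4,7,8,8a-octahydroazulen-4-yl 4-methoxybenzoate
Conditions: 4-MeOC6H4COCl, Et3N, DMAP (cat.), CH2Cl2, 0 °C to rt
Reagents that add atoms: 4-methoxybenzoyl chloride, COc1ccc(cc1)C(Cl)=O
Why: DMAP-catalysed acylation (nucleophilic catalysis) selects the secondary allylic C6 hydroxyl because the tertiary C4 hydroxyl is too hindered, and C6 keeps its configuration since its C–O bond is not broken.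

Compound list
1 | (S)-terpinen-4-ol, (1S)-4-methyl-1-(propan-2-yl)cyclohex-3-en-1-ol | CC1=CC[C@](O)(C(C)C)CC1 | starting material
2 | (S)-terpinen-4-yl tert-butyldimethylsilyl ether | CC1=CC[C@](O[Si](C)(C)C(C)(C)C)(C(C)C)CC1 | intermediate
3 | (3S)-3-(tert-butyldimethylsilyloxy)-6-hydroperoxy-6-methoxy-3-(propan-2-yl)heptanal, not isolated | CC(OC)(OO)CC[C@@](O[Si](C)(C)C(C)(C)C)(C(C)C)CC=O | intermediate
4 | (5S)-5-(tert-butyldimethylsilyloxy)-5-(2,2-dimethoxyethyl)-6-methylheptan-2-one | CC(=O)CC[C@@](O[Si](C)(C)C(C)(C)C)(C(C)C)CC(OC)OC | intermediate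
5 | (8S)-8-(tert-butyldimethylsilyloxy)-8-(2,2-dimethoxyethyl)-2,9-dimethyldec-1-en-5-one | C=C(C)CCC(=O)CC[C@@](O[Si](C)(C)C(C)(C)C)(C(C)C)CC(OC)OC | intermediate
6 | (3S)-3-(tert-butyldimethylsilyloxy)-9-methyl-6-oxo-3-(propan-2-yl)dec-9-enal, not isolated | C=C(C)CCC(=O)CC[C@@](O[Si](C)(C)C(C)(C)C)(C(C)C)CC=O | intermediate
7 | (5R)-5-(tert-butyldimethylsilyloxy)-2-(3-methylbut-3-en-1-yl)-5-(propan-2-yl)cyclopent-1-ene-1-carbaldehyde | O=CC1=C(CCC(C)=C)CC[C@@]1(O[Si](C)(C)C(C)(C)C)C(C)C | intermediate
8 | (5R)-5-hydroxy-2-(3-methylbut-3-en-1-yl)-5-(propan-2-yl)cyclopent-1-ene-1-carbaldehyde | O=CC1=C(CCC(C)=C)CC[C@@]1(O)C(C)C | intermediate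
9 | (1S,2R,5S)-2-hydroxy-5-methyl-5-(3-methylbut-3-en-1-yl)-2-(propan-2-yl)cyclopentane-1-carbaldehyde, not isolated | O=C[C@H]1[C@@](C)(CCC(C)=C)CC[C@@]1(O)C(C)C | intermediate
10 | (1R,2R,5S)-2-hydroxy-5-methyl-5-(3-methylbut-3-en-1-yl)-2-(propan-2-yl)cyclopentane-1-carbaldehyde | O=C[C@@H]1[C@@](C)(CCC(C)=C)CC[C@@]1(O)C(C)C | intermediate
11 | (1R,2S,3S)-2-[(1S)-1-hydroxyprop-2-en-1-yl]-3-methyl-3-(3-methylbut-3-en-1-yl)-1-(propan-2-yl)cyclopentan-1-ol | C=C[C@H](O)[C@@H]1[C@@](C)(CCC(C)=C)CC[C@@]1(O)C(C)C | intermediate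
12 | (3R,3aS,4S,8aS)-6,8a-dimethyl-3-(propan-2-yl)-1,2,3,3a,4,7,8,8a-octahydroazulene-3,4-diol | O[C@H]1C=C(C)CC[C@@]2(C)CC[C@@](O)(C(C)C)[C@H]12 | intermediate
13 | (3R,3aS,4S,8aS)-3-hydroxy-6,8a-dimethyl-3-(propan-2-yl)-1,2,3,3a,4,7,8,8a-octahydroazulen-4-yl 4-methoxybenzoate | COc1ccc(C(=O)O[C@H]2C=C(C)CC[C@@]3(C)CC[C@@](O)(C(C)C)[C@H]23)cc1 | target

Total step count: 9. Longest linear sequence: 9 steps, from 1 to 13.

Steps most likely to fail

1. Step 4.
   - What may go wrong: beta-elimination of the C4 silyloxy group from the enamine, or aldolisation in the reverse sense.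
   - The fallback sets out from 5 and comes back at 7.
   - Acetal hydrolysis followed by Pinnick oxidation (NaClO2, NaH2PO4, 2-methylbut-2-ene) would give keto acid F1.
   - A nucleophile-catalysed aldol-lactonisation (2-bromo-1-propylpyridinium triflate, 4-pyrrolidinopyridine, iPr2NEt, CH2Cl2) would form the same C1–C5 bond from the acylammonium enolate. It would trap the C1 alkoxide at once as cis-fused beta-lactone F2.
   - DBU would open the strained lactone by E1cB loss of the carboxylate, a far better leaving group than the silyloxide, to give cyclopentenecarboxylic acid F3.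
   - Mixed-anhydride reduction (iBuOCOCl, N-methylmorpholine; then NaBH4) would give allylic alcohol F4, and MnO2 oxidation would return to 7.

2. Step 6.
   - What may go wrong: slow or 1,2-selective attack on the tetrasubstituted enal, incomplete facial control, or retro-aldol ring opening during the base equilibration.
   - The fallback sets out from 8 and comes back at 10.
   - Silylation of the C4 hydroxyl with BrCH2SiMe2Cl (imidazole, DMF) would give bromomethylsilyl ether F5.
   - Bu3SnH and AIBN (benzene, 80 °C) would generate the alpha-silyl radical, held on the face of the C4 oxygen. It would add to C1 in a 6-endo, Michael-type silicon-tethered radical cyclisation to give cyclic siloxane F6.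
   - TBAF in wet DMF at 70 °C would cleave both the Si–C and the Si–O bond. This leaves CH3 on C1 cis to the C4 hydroxyl, and the mildly basic medium should equilibrate C5 to give 10.

3. Step 7.
   - What may go wrong: poor facial selectivity if open transition states compete with the magnesium chelate.
   - The fallback sets out from 10 and comes back at 12.
   - The addition is run without regard to selectivity, so that 11 is accompanied by C6-epimeric diene diol F7.
   - Metathesis as in step 8 would give 12 together with C6-epimeric bicyclic diol F8.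
   - MnO2 would oxidise both allylic carbinols to the single hydroxy enone F9.
   - Hydroxyl-directed Evans–Saksena reduction with Me4NBH(OAc)3 (MeCN/AcOH, −20 °C) would deliver hydride from the face of the C4 hydroxyl and give 12.

Further compounds
F1 | step 4 | (3S)-3-(tert-butyldimethylsilyloxy)-9-methyl-6-oxo-3-(propan-2-yl)dec-9-enoic acid | C=C(C)CCC(=O)CC[C@@](O[Si](C)(C)C(C)(C)C)(C(C)C)CC(=O)O
F2 | step 4 | cis-fused 2-(tert-butyldimethylsilyloxy)-5-(3-methylbut-3-en-1-yl)-2-(propan-2-yl)-6-oxabicyclo[3.2.0]heptan-7-one | O=C1OC2(CCC(C)=C)CC[C@@](O[Si](C)(C)C(C)(C)C)(C(C)C)C12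
F3 | step 4 | (5R)-5-(tert-butyldimethylsilyloxy)-2-(3-methylbut-3-en-1-yl)-5-(propan-2-yl)cyclopent-1-ene-1-carboxylic acid | OC(=O)C1=C(CCC(C)=C)CC[C@@]1(O[Si](C)(C)C(C)(C)C)C(C)C
F4 | step 4 | [(5R)-5-(tert-butyldimethylsilyloxy)-2-(3-methylbut-3-en-1-yl)-5-(propan-2-yl)cyclopent-1-en-1-yl]methanol | OCC1=C(CCC(C)=C)CC[C@@]1(O[Si](C)(C)C(C)(C)C)C(C)C
F5 | step 6 | (5R)-5-[(bromomethyl)dimethylsilyloxy]-2-(3-methylbut-3-en-1-yl)-5-(propan-2-yl)cyclopent-1-ene-1-carbaldehyde | O=CC1=C(CCC(C)=C)CC[C@@]1(O[Si](C)(C)CBr)C(C)C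
F6 | step 6 | cyclic siloxane aldehyde with C4–O–SiMe2–CH2–C1 bridge, C5 unassigned | O=CC1[C@@]2(CCC(C)=C)CC[C@]1(C(C)C)O[Si](C)(C)C2
F7 | step 7 | (1R,2S,3S)-2-[(1R)-1-hydroxyprop-2-en-1-yl]-3-methyl-3-(3-methylbut-3-en-1-yl)-1-(propan-2-yl)cyclopentan-1-ol | C=C[C@@H](O)[C@@H]1[C@@](C)(CCC(C)=C)CC[C@@]1(O)C(C)C
F8 | step 7 | (3R,3aS,4R,8aS)-6,8a-dimethyl-3-(propan-2-yl)-1,2,3,3a,4,7,8,8a-octahydroazulene-3,4-diol | O[C@@H]1C=C(C)CC[C@@]2(C)CC[C@@](O)(C(C)C)[C@H]12
F9 | step 7 | (3R,3aR,8aS)-3-hydroxy-6,8a-dimethyl-3-(propan-2-yl)-2,3,3a,7,8,8a-hexahydroazulen-4(1H)-one | O=C1C=C(C)CC[C@@]2(C)CC[C@@](O)(C(C)C)[C@H]12
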